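Retrosynthesis: the imide is cut at N–C16 and C12–C13 (aldol), ring B at C8–C9, then C9=C11 (olefination), C6–C7 (bromoallylation), C9–C10 ([2,3] shift) and C5–C6 (carbonylation). This leaves ring A of actinol.
Enabling feature: in ring B (C5–C10), C8 is sp2, carries the methylene C17 and is bonded to the methine C9, whose C11–C12 arm ends at carbonyl level. C8 can therefore be a vinyl radical and C9 the β-carbon of a C9=C11–C12 enoate.
Forward: ring A comes from actinol, the C9 arm is grown on C10 and the C6–C8 arm on C5, ring B closes in the radical step, and the succinimide ring closes last.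
Stereochemistry: the C–O bond of (4R,6R)-actinol points the same way as the final C2–Cl bond, so C2 is reached by two inversions. C10 follows from C2 ([2,3] shift anti to the 2β-ether), and C5 from the ring A chair (hydroboration anti to the axial methyls).
C6 comes from a chiral 2-bromoallylborane, C9 from the chair-like radical transition state, and C12 and C13 from an Evans syn aldol.
Key step: step 18

Remark on notation: labdane numbers are used for all intermediates (ring A = C1–C5 and C10), and α/β refer to the target drawn with the C10 methyl β.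
Assumption: the (R,R)-stilbenediamine controller is taken to deliver the 2-bromoallyl group to the Re face of an aldehyde (chair transition state with the formyl hydrogen next to a sulfonyl oxygen). Its antipode is equally available.
Assumption: compounds 1, 7, 19, 26, 32 and 33 and the bis-sulfonamide controller are taken as commercial.

Step 1
Reactants: 1 (4R,6R)-actinol
Product: 2 (4S,6R)-4-(4-methoxyphenoxy)-2,2,6-trimethylcyclohexanone (2β-OPMP ketone)
Conditions: 4-MeOC6H4OH, PPh3, DIAD, THF, 0 °C → rt
Reagents that add atoms: 4-methoxyphenol, COc1ccc(O)cc1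
Why: Mitsunobu etherification, in which the phenol displaces the oxyphosphonium group by SN2, so the 2α-oxygen of actinol becomes the 2β-aryl ether and is protected in the same operation.

Step 2
Reactants: 2 2β-OPMP ketone
Product: 4 (4S)-4-(4-methoxyphenoxy)-2,6,6-trimethylcyclohex-1-en-1-yl triflate, via lithium enolate 3 (not isolated)
Conditions: LDA, THF, −78 → 0 °C; PhNTf2, 0 °C → rt
Reagents that add atoms: N-phenylbis(trifluoromethanesulfonimide), O=S(=O)(N(c1ccccc1)S(=O)(=O)C(F)(F)F)C(F)(F)F
Why: Enolate O-sulfonylation; C4 is quaternary, so only H-10 can be removed and a single tetrasubstituted C5=C10 enol triflate can form, which erases the C10 centre of actinol on purpose.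

Step 3
Reactants: 4 enol triflate
Product: 5 methyl (4S)-4-(4-methoxyphenoxy)-2,6,6-trimethylcyclohex-1-ene-1-carboxylate
Conditions: Pd(OAc)2 (cat.), PPh3, CO (1 atm), MeOH, Et3N, DMF, 60 °C
Reagents that add atoms: carbon monoxide, [C-]#[O+]; methanol, CO
Why: Palladium-catalysed alkoxycarbonylation of an enol triflate (oxidative addition, CO insertion, methanolysis) brings in C6 and is established for 2,6,6-trimethylcyclohexenyl triflates.

Step 4
Reactants: 5 unsaturated ester
Product: 6 [(4S)-4-(4-methoxyphenoxy)-2,6,6-trimethylcyclohex-1-en-1-yl]methanol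
Conditions: DIBAL-H, CH2Cl2, −78 → 0 °C
Reagents that add atoms: none
Why: 1,2-Reduction of a conjugated ester with DIBAL-H should give the allylic alcohol without touching the aryl ether.

Step 5
Reactants: 6 allylic alcohol; 7 tributyl(iodomethyl)stannane
Product: 9 tributylstannylmethyl ether of 6, via potassium alkoxide 8 (not isolated)
Conditions: KH, THF, 0 °C; 7, 0 °C → rt
Reagents that add atoms: none
Why: Williamson etherification of the primary alkoxide with the reactive iodomethylstannane attaches the future C9 to the C6 oxygen.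

Step 6
Reactants: 9 stannylmethyl ether
Product: 11 [(1S,5R)-5-(4-methoxyphenoxy)-1,3,3-trimethyl-2-methylidenecyclohexyl]methanol (10α-CH2OH; 10β-Me; 2β-OPMP; C5=C6 methylidene), via lithiomethyl ether 10 (not isolated)
Conditions: n-BuLi, THF, −78 °C; H2O
Reagents that add atoms: none
Why: Still–Wittig [2,3]-sigmatropic rearrangement; the C9–C10 bond forms axially on the half-chair that keeps the 2β-aryloxy group equatorial. That is the α face, where C9 meets H-2 and not the ether, and this sets C10 and moves the alkene to C5=C6.

Step 7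
Reactants: 11 homoallylic alcohol
Product: 12 TBDPS ether of 11 (10α-CH2OTBDPS)
Conditions: TBDPSCl, imidazole, DMF, rt
Reagents that add atoms: tert-butyl(chloro)diphenylsilane, CC(C)(C)[Si](Cl)(c1ccccc1)c1ccccc1
Why: Silyl ether formation; TBDPS should survive Ce(IV), triflation, borane and the boron allylating agent, and can later be removed with fluoride beside an acetate.

Step 8
Reactants: 12 aryl silyl diether
Product: 13 2β-alcohol (PMP removed from 12)
Conditions: CAN, MeCN–H2O (4:1), 0 °C
Reagents that add atoms: none
Why: Oxidative cleavage of a p-methoxyphenyl ether by Ce(IV), in which the arene leaves as quinone and the C2–O bond is untouched, so the 2β configuration is kept.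

Step 9
Reactants: 13 2β-alcohol
Product: 15 2α-chloride (ring A with 2α-Cl; 4,4-Me2; 5-methylidene; 10β-Me; 10α-CH2OTBDPS), via C2 triflate 14 (not isolated)
Conditions: Tf2O, 2,6-lutidine, CH2Cl2, −30 °C; Bu4NCl, −30 °C → rt
Reagents that add atoms: tetrabutylammonium chloride, CCCC[N+](CCCC)(CCCC)CCCC.[Cl-]
Why: SN2 displacement of a secondary triflate by chloride with inversion; the small, very reactive leaving group reacts from the chair in which it is axial, and chloride enters from the open α side to give the equatorial 2α-chloride.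

Step 10
Reactants: 15 2α-chloride
Product: 17 C6 primary alcohol (5α-H; equatorial CH2OH on C5 trans to C9), via primary alkylborane 16 (not isolated)
Conditions: BH3·THF, THF, 0 °C → rt; NaOH, H2O2, 0 °C
Reagents that add atoms: hydrogen peroxide, OO
Why: Hydroboration–oxidation (anti-Markovnikov syn addition); with the chloride equatorial, ring A sits in the chair that has the C4β and C10β methyls axial. Borane therefore reaches the methylene from the α face and places H-5 α.

Step 11
Reactants: 17 primary alcohol
Product: 18 C6 aldehyde (5α-H)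
Conditions: DMP, CH2Cl2, 0 °C → rt
Reagents that add atoms: none
Why: Dess–Martin oxidation under near-neutral conditions should give the aldehyde without epimerising C5.

Step 12
Reactants: 19 2,3-dibromopropene
Product: 20 (2-bromoallyl)tributylstannane
Conditions: Bu3SnH, LDA, THF, 0 °C; 19, −78 °C
Reagents that add atoms: tributyltin hydride, CCCC[SnH](CCCC)CCCC
Why: SN2 substitution of the allylic bromide by the stannyl anion, with the vinylic bromide left in place at low temperature.

Step 13
Reactants: 18 C6 aldehyde; 20 (2-bromoallyl)tributylstannane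
Product: 22 (6R)-2-bromoallyl carbinol (future 6β-OH), via 2-bromoallyl diazaborolidine 21 (not isolated)
Conditions: (R,R)-[TsNHCH(Ph)]2, BBr3, CH2Cl2, 0 → 23 °C; 20, 23 °C; 18, −78 °C
Reagents that add atoms: none
Why: Asymmetric allylboration through a closed six-membered chair; tin-to-boron exchange gives the chiral borane 21, whose controller directs C7 to the Re face of the formyl group (6R). Reagent control is chosen because the two flanks C4 and C10 are too alike for substrate control.

Step 14
Reactants: 22 carbinol
Product: 23 6-acetate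
Conditions: Ac2O, DMAP, pyridine, rt → 40 °C
Reagents that add atoms: acetic anhydride, CC(=O)OC(C)=O
Why: DMAP-catalysed acylation; the small acetate is chosen because this oxygen becomes axial between two axial methyls in ring B.

Step 15
Reactants: 23 acetate silyl ether
Product: 24 C9 primary alcohol
Conditions: HF·pyridine, THF, 0 °C → rt
Reagents that add atoms: none
Why: Fluoride desilylation under mildly acidic conditions, which should spare the acetate, the vinylic bromide and the chloride.

Step 16
Reactants: 24 C9 alcohol
Product: 25 C9 aldehyde (formyl group on quaternary C10)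
Conditions: DMP, CH2Cl2, rt
Reagents that add atoms: none
Why: Dess–Martin oxidation of the neopentyl alcohol to a non-enolisable aldehyde.

Step 17
Reactants: 25 C9 aldehyde; 26 trimethyl phosphonoacetate
Product: 28 ring A chloro acetate bearing the (6R)-acetoxy-2-bromoallyl arm on C5 and the methyl (E)-C9=C11 enoate on C10, via sodium phosphonate 27 (not isolated)
Conditions: 26, NaH, THF, 0 °C; 25, 0 °C → rt
Reagents that add atoms: none
Why: Horner–Wadsworth–Emmons olefination; the stabilised anion should tolerate the acetate, and a hindered aldehyde favours the E-enoate.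

Step 18
Reactants: 28 bromoallyl enoate
Product: 29 methyl 6β-acetoxy-2α-chloro-13,14,15,16-tetranorlabd-8(17)-en-12-oate
Conditions: Bu3SnH (1.2 equiv, syringe pump), AIBN (cat.), PhH (0.01 M), 80 °C
Reagents that add atoms: none
Why: The stannyl radical abstracts the vinylic bromine of 28 to give the σ-type C8 vinyl radical, which adds to C9, the β-carbon of the enoate; the ester-stabilised C11 radical then takes hydrogen from Bu3SnH and carries the chain (tin hydride mediated cyclisation of a 2-bromo-1-alkene onto an acrylate, an intramolecular Giese-type addition). Ring B (C5–C10) closes in the 6-exo-trig mode, since the 7-endo path would need attack at the α-carbon C11 and is opposed by polarity and ring size. C9 is the only new stereocentre and is set by a chair-like transition state on the ring A chair, where C6 and C9 are trans-diequatorial: the alkene turns C11 outward, anti to C5, because the other rotamer eclipses C11 with the C10–C5 bond, so C11 ends equatorial (β) and H-9 axial (α). The step needs C–Br over C–Cl selectivity, which the much faster halogen abstraction from a vinylic bromide than from a secondary chloride secures with only a small excess of hydride. It also needs ring closure to outrun hydrogen transfer to the vinyl radical, which slow hydride addition at high dilution and the electron-poor acceptor should provide. The small axial acetate limits the 1,3-diaxial load against the C4β and C10β methyls, and C17, the chloride and the C12 ester emerge in their final places.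

Step 19
Reactants: 29 decalin acetate ester
Product: 30 2α-chloro-13,14,15,16-tetranorlabd-8(17)-ene-6β,12-diol
Conditions: DIBAL-H (excess), CH2Cl2, −78 → 0 °C
Reagents that add atoms: none
Why: Hydride reduction takes the ester to the primary alcohol and cleaves the acetate in the same flask. This avoids a half-reduction beside an acetate and a late basic deacetylation beside the imide.

Step 20
Reactants: 30 diol
Product: 31 2α-chloro-6β-hydroxy-13,14,15,16-tetranorlabd-8(17)-en-12-al
Conditions: TEMPO (cat.), PhI(OAc)2, CH2Cl2, rt
Reagents that add atoms: none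
Why: Oxoammonium (TEMPO) oxidation is selective for the primary C12 alcohol, and the axial 6β-hydroxyl between two axial methyls should not react.

Step 21
Reactants: 32 3-cyanopropanoic acid; 33 (R)-4-benzyloxazolidin-2-one
Product: 35 (R)-4-benzyl-3-(3-cyanopropanoyl)oxazolidin-2-one, via mixed pivalic anhydride 34 (not isolated)
Conditions: PivCl, Et3N, THF, −20 °C; 33, LiCl, rt
Reagents that add atoms: none
Why: N-Acylation of the auxiliary through a mixed anhydride, which reacts at its less hindered carbonyl; the nitrile serves as a masked primary amide.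

Step 22
Reactants: 31 C12 aldehyde; 35 cyanopropanoyl oxazolidinone
Product: 37 (12S,13R)-syn aldol adduct (C13 bears CH2CN and the N-acyl oxazolidinone carbonyl C16), via Z boron enolate 36 (not isolated)
Conditions: 35 (excess), Bu2BOTf, Et3N, CH2Cl2, −78 → 0 °C; 31, −78 → 0 °C; pH 7 buffer, MeOH, H2O2
Reagents that add atoms: none
Why: Evans syn aldol through a Zimmerman–Traxler chair, in which the (R)-benzyl auxiliary sets 12S and 13R; the buried 6β-hydroxyl is left free and any enolate it protonates is covered by the excess.

Step 23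
Reactants: 37 aldol adduct
Product: 39 haterumaimide F, via primary amide 38 (not isolated)
Conditions: [PtH(PMe2OH)(PMe2O)2H] (cat.), EtOH–H2O, 80 °C
Reagents that add atoms: water, O
Why: Neutral platinum-catalysed nitrile hydration (Ghaffar–Parkins catalyst) followed by 5-exo-trig N-acylation; the amide nitrogen attacks the activated carbonyl C16 and expels the auxiliary, and no base is present to disturb C13 or the β-hydroxy unit.

Compound list
1 | (4R,6R)-actinol, (4R,6R)-4-hydroxy-2,2,6-trimethylcyclohexanone | O=C1C(C)(C)C[C@H](O)C[C@H]1C | starting material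
2 | (4S,6R)-4-(4-methoxyphenoxy)-2,2,6-trimethylcyclohexanone | O=C1C(C)(C)C[C@@H](Oc2ccc(OC)cc2)C[C@H]1C | intermediate
3 | lithium enolate of 2 (C5=C10) | CC1=C([O-])C(C)(C)C[C@@H](Oc2ccc(OC)cc2)C1.[Li+] | intermediate
4 | (4S)-4-(4-methoxyphenoxy)-2,6,6-trimethylcyclohex-1-en-1-yl triflate | CC1=C(OS(=O)(=O)C(F)(F)F)C(C)(C)C[C@@H](Oc2ccc(OC)cc2)C1 | intermediate
5 | methyl (4S)-4-(4-methoxyphenoxy)-2,6,6-trimethylcyclohex-1-ene-1-carboxylate | CC1=C(C(=O)OC)C(C)(C)C[C@@H](Oc2ccc(OC)cc2)C1 | intermediate
6 | [(4S)-4-(4-methoxyphenoxy)-2,6,6-trimethylcyclohex-1-en-1-yl]methanol | CC1=C(CO)C(C)(C)C[C@@H](Oc2ccc(OC)cc2)C1 | intermediate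
7 | tributyl(iodomethyl)stannane | CCCC[Sn](CI)(CCCC)CCCC | starting material
8 | potassium alkoxide of 6 | CC1=C(C[O-])C(C)(C)C[C@@H](Oc2ccc(OC)cc2)C1.[K+] | intermediate
9 | tributylstannylmethyl ether of 6 | CC1=C(COC[Sn](CCCC)(CCCC)CCCC)C(C)(C)C[C@@H](Oc2ccc(OC)cc2)C1 | intermediate
10 | lithiomethyl ether of 6 | CC1=C(COC[Li])C(C)(C)C[C@@H](Oc2ccc(OC)cc2)C1 | intermediate
11 | [(1S,5R)-5-(4-methoxyphenoxy)-1,3,3-trimethyl-2-methylidenecyclohexyl]methanol | C=C1C(C)(C)C[C@@H](Oc2ccc(OC)cc2)C[C@]1(C)CO | intermediate
12 | TBDPS ether of 11 | C=C1C(C)(C)C[C@@H](Oc2ccc(OC)cc2)C[C@]1(C)CO[Si](c1ccccc1)(c1ccccc1)C(C)(C)C | intermediate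
13 | 2β-alcohol (10β-Me, 10α-CH2OTBDPS, 5-methylidene) | C=C1C(C)(C)C[C@@H](O)C[C@]1(C)CO[Si](c1ccccc1)(c1ccccc1)C(C)(C)C | intermediate
14 | 2β-triflate of 13 | C=C1C(C)(C)C[C@@H](OS(=O)(=O)C(F)(F)F)C[C@]1(C)CO[Si](c1ccccc1)(c1ccccc1)C(C)(C)C | intermediate
15 | 2α-chloride (10β-Me, 10α-CH2OTBDPS, 5-methylidene) | C=C1C(C)(C)C[C@H](Cl)C[C@]1(C)CO[Si](c1ccccc1)(c1ccccc1)C(C)(C)C | intermediate
16 | primary alkylborane (BH2 on C6, 5α-H) | BC[C@H]1C(C)(C)C[C@H](Cl)C[C@]1(C)CO[Si](c1ccccc1)(c1ccccc1)C(C)(C)C | intermediate
17 | C6 primary alcohol (5α-H, 2α-Cl) | OC[C@H]1C(C)(C)C[C@H](Cl)C[C@]1(C)CO[Si](c1ccccc1)(c1ccccc1)C(C)(C)C | intermediate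
18 | C6 aldehyde (5α-H, 2α-Cl) | O=C[C@H]1C(C)(C)C[C@H](Cl)C[C@]1(C)CO[Si](c1ccccc1)(c1ccccc1)C(C)(C)C | intermediate
19 | 2,3-dibromopropene | C=C(Br)CBr | starting material
20 | (2-bromoallyl)tributylstannane | C=C(Br)C[Sn](CCCC)(CCCC)CCCC | intermediate
21 | (4R,5R)-2-(2-bromoallyl)-4,5-diphenyl-1,3-ditosyl-1,3,2-diazaborolidine | C=C(Br)CB1N(S(=O)(=O)c2ccc(C)cc2)[C@H](c2ccccc2)[C@@H](c2ccccc2)N1S(=O)(=O)c1ccc(C)cc1 | intermediate
22 | (6R)-2-bromoallyl carbinol | C=C(Br)C[C@@H](O)[C@H]1C(C)(C)C[C@H](Cl)C[C@]1(C)CO[Si](c1ccccc1)(c1ccccc1)C(C)(C)C | intermediate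
23 | 6-acetate of 22 | C=C(Br)C[C@@H](OC(C)=O)[C@H]1C(C)(C)C[C@H](Cl)C[C@]1(C)CO[Si](c1ccccc1)(c1ccccc1)C(C)(C)C | intermediate
24 | C9 primary alcohol | C=C(Br)C[C@@H](OC(C)=O)[C@H]1C(C)(C)C[C@H](Cl)C[C@]1(C)CO | intermediate
25 | C9 aldehyde | C=C(Br)C[C@@H](OC(C)=O)[C@H]1C(C)(C)C[C@H](Cl)C[C@]1(C)C=O | intermediate
26 | trimethyl phosphonoacetate | COC(=O)CP(=O)(OC)OC | starting material
27 | sodium salt of 26 | COC(=O)[CH-]P(=O)(OC)OC.[Na+] | intermediate
28 | ring A chloro acetate with 2-bromoallyl arm on C5 and methyl (E)-enoate on C10 | C=C(Br)C[C@@H](OC(C)=O)[C@H]1C(C)(C)C[C@H](Cl)C[C@]1(C)/C=C/C(=O)OC | intermediate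
29 | methyl 6β-acetoxy-2α-chloro-13,14,15,16-tetranorlabd-8(17)-en-12-oate | C=C1C[C@@H](OC(C)=O)[C@H]2C(C)(C)C[C@H](Cl)C[C@]2(C)[C@H]1CC(=O)OC | intermediate
30 | 2α-chloro-13,14,15,16-tetranorlabd-8(17)-ene-6β,12-diol | C=C1C[C@@H](O)[C@H]2C(C)(C)C[C@H](Cl)C[C@]2(C)[C@H]1CCO | intermediate
31 | 2α-chloro-6β-hydroxy-13,14,15,16-tetranorlabd-8(17)-en-12-al | C=C1C[C@@H](O)[C@H]2C(C)(C)C[C@H](Cl)C[C@]2(C)[C@H]1CC=O | intermediate
32 | 3-cyanopropanoic acid | N#CCCC(=O)O | starting material
33 | (R)-4-benzyloxazolidin-2-one | O=C1N[C@H](Cc2ccccc2)CO1 | starting material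
34 | 3-cyanopropanoic pivalic anhydride | N#CCCC(=O)OC(=O)C(C)(C)C | intermediate
35 | (R)-4-benzyl-3-(3-cyanopropanoyl)oxazolidin-2-one | N#CCCC(=O)N1[C@H](Cc2ccccc2)COC1=O | intermediate
36 | (Z)-dibutylboron enolate of 35 | N#CC/C=C(\OB(CCCC)CCCC)N1[C@H](Cc2ccccc2)COC1=O | intermediate
37 | (12S,13R)-syn aldol adduct | C=C1C[C@@H](O)[C@H]2C(C)(C)C[C@H](Cl)C[C@]2(C)[C@H]1C[C@H](O)[C@@H](CC#N)C(=O)N1[C@H](Cc2ccccc2)COC1=O | intermediate
38 | primary amide from 37 | C=C1C[C@@H](O)[C@H]2C(C)(C)C[C@H](Cl)C[C@]2(C)[C@H]1C[C@H](O)[C@@H](CC(N)=O)C(=O)N1[C@H](Cc2ccccc2)COC1=O | intermediate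
39 | haterumaimide F | C=C1C[C@@H](O)[C@H]2C(C)(C)C[C@H](Cl)C[C@]2(C)[C@H]1C[C@H](O)[C@H]1CC(=O)NC1=O | target

Total steps: 23. Longest linear sequence: 21 (steps 1–11, 13–20, 22 and 23).

Steps most likely to fail

Step 9. Loss of triflic acid toward C1 or C3 may outrun substitution, because both processes need the strained chair with the leaving group axial between the C4β and C10β methyls. The fallback replaces the ionic displacement with a radical one; it sets out from 13 and returns at 15. Alcohol 13 is acylated with methyl chlorooxoacetate (Et3N, DMAP, CH2Cl2) to the methyl oxalate F1. This is saponified with CsOH to the cesium oxalate F2. Irradiation of F2 (blue light, iridium photocatalyst) with ethyl trichloroacetate should cause oxidation and double decarboxylation to the planar C2 radical. That radical should take chlorine on the face away from the two axial methyls of the chair that keeps the large silyloxymethyl group equatorial, which gives 15. The methylene, flanked by two quaternary carbons, should resist radical addition.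

Step 13. Addition to a formyl group held between two quaternary carbons may be slow, and the facial selectivity poor. The fallback separates bond formation from stereocontrol; it sets out from 18 and returns at 22. An indium Barbier reaction of 18 with 19 (THF–H2O) should give the C6-epimeric carbinol mixture F3. Dess–Martin oxidation converts this into the 2-bromoallyl ketone F4. CBS reduction with (S)-Me-CBS and catecholborane then distinguishes the very large ring A residue from the CH2 side and should give the 6R alcohol 22.

Step 18. Hydrogen transfer to the vinyl radical before ring closure (simple debromination) may compete, because C9 lies next to the quaternary C10. The fallback forms the same C8–C9 bond by an organopalladium route; it sets out from 28 and returns at 29. A reductive Heck cyclisation (Pd(OAc)2, PPh3, HCO2Na, DMF, 80 °C) proceeds by oxidative addition at C–Br, 6-exo syn-carbopalladation of the enoate through the same chair, and hydride transfer from formate to the palladium enolate. The secondary chloride should be inert. This detour makes no compound outside the list (F0).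

Further compounds
F1 | step 9 | methyl oxalate of 13 | C=C1C(C)(C)C[C@@H](OC(=O)C(=O)OC)C[C@]1(C)CO[Si](c1ccccc1)(c1ccccc1)C(C)(C)C
F2 | step 9 | cesium oxalate of 13 | C=C1C(C)(C)C[C@@H](OC(=O)C(=O)[O-])C[C@]1(C)CO[Si](c1ccccc1)(c1ccccc1)C(C)(C)C.[Cs+]
F3 | step 13 | 2-bromoallyl carbinol, mixture of C6 epimers | C=C(Br)CC(O)[C@H]1C(C)(C)C[C@H](Cl)C[C@]1(C)CO[Si](c1ccccc1)(c1ccccc1)C(C)(C)C
F4 | step 13 | 2-bromoallyl ketone (C6=O) | C=C(Br)CC(=O)[C@H]1C(C)(C)C[C@H](Cl)C[C@]1(C)CO[Si](c1ccccc1)(c1ccccc1)C(C)(C)C
F0 | step 18 | none | none
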